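At late times the readings still fall short of the G charged. At the last reading of Tuesday's run G stands at 11.6% and D at 51.1%, so 37.3% of the G charged is in neither form. G evidently has an unseen partner, and G with that partner is called here the pool.

| flask | G | L | remark | time |
|---|---|---|---|---|
| Saturday's | 0.030 M | 0.90 equiv | run made earlier |  |
| Tuesday's | 0.055 M | 0.90 equiv | run made earlier |  |
| Wednesday's | 0.14 M | 0.90 equiv | run made earlier |  |
| Friday's | 0.10 M | 1.2 equiv | run made earlier |  |
| south-west | 0.10 M | 0.900 equiv |  | 4.0 min |
| south-east | 0.050 M | 0.900 equiv |  | 4.0 min |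
| north-east | 0.15 M | 0.900 equiv |  | 4.0 min |
| south | 0.060 M | 0.600 equiv |  | 4.0 min |
| east | 0.10 M | 1.40 equiv |  | 4.0 min |
| north-west | 0.025 M | 0.900 equiv |  | 4.0 min |

| run | time / min | D / % | G / % |
|---|---|---|---|
| Saturday's | 0.333 | 1.7 | 42.1 |
| Saturday's | 0.667 | 7.2 | 28.5 |
| Saturday's | 1.00 | 9.4 | 23.8 |
| Saturday's | 2.00 | 25.3 | 18.6 |
| Saturday's | 4.00 | 41.7 | 15.5 |
| Tuesday's | 0.333 | 1.5 | 42.0 |
| Tuesday's | 1.00 | 15.0 | 22.6 |
| Tuesday's | 2.00 | 35.7 | 18.4 |
| Tuesday's | 3.00 | 45.2 | 14.0 |
| Tuesday's | 4.00 | 51.1 | 11.6 |
| Wednesday's | 0.833 | 10.9 | 27.7 |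
| Wednesday's | 1.50 | 28.8 | 19.0 |
| Wednesday's | 2.50 | 51.2 | 13.6 |
| Wednesday's | 3.00 | 57.0 | 11.1 |
| Wednesday's | 4.00 | 63.8 | 10.4 |
| Friday's | 0.833 | 12.5 | 24.8 |
| Friday's | 1.50 | 30.9 | 17.3 |
| Friday's | 2.50 | 57.0 | 12.2 |
| Friday's | 3.00 | 62.0 | 8.8 |
| Friday's | 4.00 | 68.9 | 6.4 |

(each reading ± 1 percentage point)

1. the flasks by amount of D, in percent of the G charged, highest first, at 4.0 min (south-west / south-east / north-east / south / east / north-west)
2. the same order at 15 min (south-west / south-east / north-east / south / east / north-west)
3. the amount of D, in percent of the G charged of the flask you put first, at 4.0 min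
4. the amount of D, in percent of the G charged of the flask you put last, at 4.0 min

- at the start none of L is in solution
- a reading or a percentage of D counts all its forms, free or not

The reckoning here starts with the main step only, L going into D one for one. D then stops at the equivalents of L, 0.900 equiv for north-west and 0.600 equiv for south, so south looks last.

The second process is speed. What comes from L is taken up by the pool, in a pseudo-first-order way, and the falling pool is replaced by its mean, the average of its starting value and that value less D. The capture constant κ is minus the logarithm of the part of L not yet turned into D, divided by mean pool and time. Saturday's last reading gives 6.55 /M/min. Tuesday's gives 5.12 /M/min, Wednesday's 3.24 /M/min and Friday's 3.26 /M/min. D sits inside its own mean pool, so two passes are taken. With Wednesday's κ, north-west falls to 22.7%.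

The rest of the flask shows in κ itself. Wednesday's and Friday's values are about equal, though their G differs, and their molar L is close, 0.126 M and 0.120 M. Saturday's κ, at 0.0270 M of L, is higher. No L is in solution at the start, and a dissolving lag that grows with the charge would read so. North-west, at 0.0225 M, takes Saturday's κ and rises to 37.4%. South, at 0.0360 M, takes the mean of Saturday's and Tuesday's, 5.84 /M/min, and gives 40.2%. So north-west, not south, comes last. East, with Friday's κ, gives 75.9%.

The forecast differs. Holding that “L looks stoichiometric and caps D”, it gives east > north-east > south-west > south-east > north-west > south at 4.0 min and east > north-east > south-west > south-east > north-west > south at 15 min. It puts east at 71% (range 66% to 76%) and south last at 35% (range 28% to 42%).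

The flasks give east > north-east > south-west > south-east > south > north-west at 4.0 min, with east at 74.2% and north-west at 37.0%, and east > north-east > south-west > south-east > north-west > south at 15 min.

    X + J → D (k = 0.210 /M/s)
    E ⇌ D, rate k2*(cs2 - [D]) while solid is left; crystals form when [D] > cs2 (solubility = 38.0 mM, k = 12.0 /s)
    Z → J (k = 0.0560 /s)
    G ⇌ X (K = 3.10, k = 0.0530 /s)
    L ⇌ Z, rate k5*(cs5 - [Z]) while solid is left; crystals form when [Z] > cs5 (solubility = 0.0650 M, k = 0.0270 /s)
    2 J → Q (k = 0.0530 /M/s)

In north-west at 0.116 min, X falls back 41 times faster than it goes on. In north-west G and X relax with a half-life of 0.165 min, far shorter than the 28 min of X by the step to D at 0.116 min. Read back from north-west's D, κ is 6.50 /M/min. The flask like north-west but with 1.50 equiv of L gives 51.2% of D, and there κ reads 5.62 /M/min, less than Saturday's and more than Tuesday's 5.12 /M/min.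

All runs come from a simulation for an exercise; noise was put on by code.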